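Ring A is built, not bought: a (4+2) cycloaddition between a 2-prenylated 1,1-dimethoxy-3-silyloxybutadiene and the terminal ynone of a cross-conjugated diynone forges the C1–C2 and C5–C6 bonds of ring A. Loss of methanol and of the silyl group then aromatizes the adduct. The step therefore exploits, and sets in one operation, the contiguous C1-acyl, C2-OMe, C3-prenyl, C4-OH array of ring A, with the prenyl group delivered between its two oxygens. The precursor diynone already carries ring B (MOM-protected, prenylated) on its second, aryl-capped alkyne, which survives as a masked carbonyl and is finally hydrated to the 1,3-diketone.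

Key step: step 10

Remark on the chemistry: the target has no stereocentre; its 1,3-diketone is drawn in the diketo form and is expected to exist largely as the chelated enol.

Step 1
Reactants: 1 5-bromo-2-methylpent-2-ene; 2 tetramethyl orthocarbonate
Product: 4 1,1,1-trimethoxy-5-methylhex-4-ene, via Grignard reagent 3 (not isolated)
Conditions: Mg, THF, rt → 40 °C; then 2 (2 equiv), toluene, 80 °C
Reagents that add atoms: none
Why: An alkyl Grignard reagent replaces one alkoxy group of a tetraalkyl orthocarbonate (orthocarbonate variant of the Bodroux–Chichibabin reaction), and the excess of 2 should suppress a second substitution.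

Step 2
Reactants: 4 1,1,1-trimethoxy-5-methylhex-4-ene
Product: 5 1,1-dimethoxy-5-methylhexa-1,4-diene
Conditions: TMSOTf, i-Pr2NEt, CH2Cl2, −20 °C → rt; pentane, filtration, distillation
Reagents that add atoms: none
Why: Elimination of methanol from an orthoester: the silyl triflate removes one methoxide as TMSOMe and the hindered amine deprotonates the dimethoxycarbenium ion at the α-carbon, under non-protic conditions that spare the trisubstituted alkene.

Step 3
Reactants: 5 1,1-dimethoxy-5-methylhexa-1,4-diene
Product: 6 3-(dimethoxymethylidene)-6-methylhept-5-en-2-one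
Conditions: AcCl, Et3N, Et2O, 0 °C → rt
Reagents that add atoms: acetyl chloride CC(Cl)=O
Why: C-Acylation of a ketene acetal by an acid chloride at its nucleophilic β-carbon, followed by loss of the now strongly acidic α-proton to the amine, should give the push–pull β-oxo ketene acetal.

Step 4
Reactants: 6 3-(dimethoxymethylidene)-6-methylhept-5-en-2-one
Product: 8 1,1-dimethoxy-2-(3-methylbut-2-en-1-yl)-3-(trimethylsilyloxy)buta-1,3-diene, via lithium enolate 7 (not isolated)
Conditions: LiN(i-Pr)2, THF, −78 °C; TMSCl, −78 °C → 0 °C; non-aqueous work-up, Kugelrohr distillation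
Reagents that add atoms: chlorotrimethylsilane C[Si](C)(C)Cl
Why: Kinetic enolization of the methyl ketone (its only α-position) and O-silylation of the cross-conjugated enolate (silyl enol ether formation) should give the 2-silyloxydiene, the doubly allylic CH2 staying untouched under kinetic control.

Step 5
Reactants: 9 4-hydroxybenzaldehyde; 10 prenyl bromide (1-bromo-3-methylbut-2-ene)
Product: 11 4-hydroxy-3-(3-methylbut-2-en-1-yl)benzaldehyde
Conditions: 10% aq KOH, rt
Reagents that add atoms: none
Why: Ortho-C-alkylation of the phenoxide in water, where hydrogen bonding shields the oxygen and the para position is blocked by the formyl group, should give the 3-prenyl phenol; the O-prenyl ether and bis-alkylated material are separated by chromatography.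

Step 6
Reactants: 11 4-hydroxy-3-(3-methylbut-2-en-1-yl)benzaldehyde
Product: 12 4-(methoxymethoxy)-3-(3-methylbut-2-en-1-yl)benzaldehyde
Conditions: MOMCl, i-Pr2NEt, CH2Cl2, 0 °C → rt
Reagents that add atoms: chloromethyl methyl ether COCCl
Why: O-Alkylation of the phenol with the chloromethyl ether (Williamson-type acetal protection) gives a MOM ether that is inert to the organolithium, methoxide and oxidation steps ahead.

Step 7
Reactants: 12 4-(methoxymethoxy)-3-(3-methylbut-2-en-1-yl)benzaldehyde
Product: 13 4-ethynyl-1-(methoxymethoxy)-2-(3-methylbut-2-en-1-yl)benzene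
Conditions: dimethyl (1-diazo-2-oxopropyl)phosphonate, K2CO3, MeOH, rt
Reagents that add atoms: dimethyl (1-diazo-2-oxopropyl)phosphonate CC(=O)C(=[N+]=[N-])P(=O)(OC)OC
Why: Seyferth–Gilbert homologation in its Ohira–Bestmann form converts the aryl aldehyde into the terminal alkyne under mild carbonate conditions that the MOM ether and the prenyl group tolerate.

Step 8
Reactants: 13 4-ethynyl-1-(methoxymethoxy)-2-(3-methylbut-2-en-1-yl)benzene; 14 3-(trimethylsilyl)prop-2-ynal
Product: 17 racemic 1-[4-(methoxymethoxy)-3-(3-methylbut-2-en-1-yl)phenyl]penta-1,4-diyn-3-ol, via lithium acetylide 15 (not isolated), via silylated diynol alkoxide 16 (not isolated)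
Conditions: n-BuLi, THF, −78 °C; 14, −78 °C; then MeOH, K2CO3 (cat.), rt
Reagents that add atoms: none
Why: 1,2-Addition of the lithium acetylide to the ynal followed by methoxide-induced protodesilylation of the C(sp)–Si bond gives the terminal diynol; the carbinol stereocentre forms as a racemate and is erased by the oxidation in step 9.

Step 9
Reactants: 17 racemic 1-[4-(methoxymethoxy)-3-(3-methylbut-2-en-1-yl)phenyl]penta-1,4-diyn-3-ol
Product: 18 1-[4-(methoxymethoxy)-3-(3-methylbut-2-en-1-yl)phenyl]penta-1,4-diyn-3-one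
Conditions: MnO2, CH2Cl2, rt; used at once
Reagents that add atoms: none
Why: MnO2 oxidation of an activated (doubly propargylic) alcohol proceeds under neutral conditions that should leave the base- and nucleophile-sensitive diynone intact.

Step 10
Reactants: 8 1,1-dimethoxy-2-(3-methylbut-2-en-1-yl)-3-(trimethylsilyloxy)buta-1,3-diene; 18 1-[4-(methoxymethoxy)-3-(3-methylbut-2-en-1-yl)phenyl]penta-1,4-diyn-3-one
Product: 21 1-[4-hydroxy-2-methoxy-3-(3-methylbut-2-en-1-yl)phenyl]-3-[4-(methoxymethoxy)-3-(3-methylbut-2-en-1-yl)phenyl]prop-2-yn-1-one, via cycloadduct 19 (not isolated), via aryl silyl ether 20 (not isolated)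
Conditions: 8 (1.3 equiv), toluene, −20 °C → rt; then 0.1 M aq HCl, THF, 0 °C
Reagents that add atoms: none
Why: The electron-rich diene 8 and the terminal ynone of 18 should combine in a concerted but strongly asynchronous (4+2) cycloaddition in which the CH2 terminus of the silyl enol ether bonds first to the unsubstituted β-alkyne carbon and the ketene acetal carbon then bonds to the carbonyl-bearing α-carbon, giving cyclohexa-1,4-diene 19. The closest known reaction type is the Diels–Alder reaction of 1,1-dimethoxy-3-silyloxybuta-1,3-dienes with alkynyl ketones and esters, whose adducts aromatize by 1,4-loss of methanol. Ring A closes as a six-membered carbocycle through the intermolecular cycloaddition itself, the two new σ-bonds (C1–C2 and C5–C6 of ring A) joining the diene termini to the two alkyne carbons; methanol is then lost from the C(OMe)2 carbon and the ring CH2 to give silyl ether 20, and dilute acid frees phenol 21. No stereocentre is created, because both sp3 ring carbons of 19 carry two identical substituents and vanish on aromatization. Regiochemistry (acyl next to OMe and para to OH) follows from the matched polarization of the push–pull diene and the ynone, and site selectivity from the terminal alkyne being less hindered and more electrophilic than the aryl-capped one, whose β-carbon is substituted and deactivated by the para-alkoxyaryl donor. The same factors, a small excess of 8 and low temperature should hold back a second cycloaddition.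

Step 11
Reactants: 21 1-[4-hydroxy-2-methoxy-3-(3-methylbut-2-en-1-yl)phenyl]-3-[4-(methoxymethoxy)-3-(3-methylbut-2-en-1-yl)phenyl]prop-2-yn-1-one
Product: 23 1-[4-hydroxy-2-methoxy-3-(3-methylbut-2-en-1-yl)phenyl]-3-[4-hydroxy-3-(3-methylbut-2-en-1-yl)phenyl]propane-1,3-dione, via enaminone 22 (not isolated)
Conditions: Et2NH (5 equiv), EtOH, rt → 40 °C; then 2 M aq HCl, MeOH, 40 °C
Reagents that add atoms: water O
Why: Aza-Michael addition of the secondary amine to the ynone at the β-carbon bearing ring B gives the enaminone, and aqueous acid then hydrolyses both the enaminone (to the 1,3-diketone) and the MOM acetal, while the methyl ether at C2 of ring A rules out cyclization to a flavone.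

Compound list
1 | 5-bromo-2-methylpent-2-ene | CC(C)=CCCBr | starting material
2 | tetramethyl orthocarbonate | COC(OC)(OC)OC | starting material
3 | (4-methylpent-3-en-1-yl)magnesium bromide | CC(C)=CCC[Mg]Br | intermediate
4 | 1,1,1-trimethoxy-5-methylhex-4-ene | COC(OC)(OC)CCC=C(C)C | intermediate
5 | 1,1-dimethoxy-5-methylhexa-1,4-diene | COC(OC)=CCC=C(C)C | intermediate
6 | 3-(dimethoxymethylidene)-6-methylhept-5-en-2-one | CC(=O)C(CC=C(C)C)=C(OC)OC | intermediate
7 | lithium 3-(dimethoxymethylidene)-6-methylhepta-1,5-dien-2-olate | [Li]OC(=C)C(CC=C(C)C)=C(OC)OC | intermediate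
8 | 1,1-dimethoxy-2-(3-methylbut-2-en-1-yl)-3-(trimethylsilyloxy)buta-1,3-diene | COC(OC)=C(CC=C(C)C)C(=C)O[Si](C)(C)C | intermediate
9 | 4-hydroxybenzaldehyde | O=Cc1ccc(O)cc1 | starting material
10 | prenyl bromide (1-bromo-3-methylbut-2-ene) | CC(C)=CCBr | starting material
11 | 4-hydroxy-3-(3-methylbut-2-en-1-yl)benzaldehyde | O=Cc1ccc(O)c(CC=C(C)C)c1 | intermediate
12 | 4-(methoxymethoxy)-3-(3-methylbut-2-en-1-yl)benzaldehyde | O=Cc1ccc(OCOC)c(CC=C(C)C)c1 | intermediate
13 | 4-ethynyl-1-(methoxymethoxy)-2-(3-methylbut-2-en-1-yl)benzene | C#Cc1ccc(OCOC)c(CC=C(C)C)c1 | intermediate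
14 | 3-(trimethylsilyl)prop-2-ynal | C[Si](C)(C)C#CC=O | starting material
15 | {[4-(methoxymethoxy)-3-(3-methylbut-2-en-1-yl)phenyl]ethynyl}lithium | [Li]C#Cc1ccc(OCOC)c(CC=C(C)C)c1 | intermediate
16 | lithium alkoxide of racemic 1-[4-(methoxymethoxy)-3-(3-methylbut-2-en-1-yl)phenyl]-5-(trimethylsilyl)penta-1,4-diyn-3-ol | C[Si](C)(C)C#CC(O[Li])C#Cc1ccc(OCOC)c(CC=C(C)C)c1 | intermediate
17 | racemic 1-[4-(methoxymethoxy)-3-(3-methylbut-2-en-1-yl)phenyl]penta-1,4-diyn-3-ol | C#CC(O)C#Cc1ccc(OCOC)c(CC=C(C)C)c1 | intermediate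
18 | 1-[4-(methoxymethoxy)-3-(3-methylbut-2-en-1-yl)phenyl]penta-1,4-diyn-3-one | C#CC(=O)C#Cc1ccc(OCOC)c(CC=C(C)C)c1 | intermediate
19 | 1-[6,6-dimethoxy-5-(3-methylbut-2-en-1-yl)-4-(trimethylsilyloxy)cyclohexa-1,4-dien-1-yl]-3-[4-(methoxymethoxy)-3-(3-methylbut-2-en-1-yl)phenyl]prop-2-yn-1-one | COC1(OC)C(CC=C(C)C)=C(O[Si](C)(C)C)CC=C1C(=O)C#Cc1ccc(OCOC)c(CC=C(C)C)c1 | intermediate
20 | 1-[2-methoxy-3-(3-methylbut-2-en-1-yl)-4-(trimethylsilyloxy)phenyl]-3-[4-(methoxymethoxy)-3-(3-methylbut-2-en-1-yl)phenyl]prop-2-yn-1-one | COc1c(C(=O)C#Cc2ccc(OCOC)c(CC=C(C)C)c2)ccc(O[Si](C)(C)C)c1CC=C(C)C | intermediate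
21 | 1-[4-hydroxy-2-methoxy-3-(3-methylbut-2-en-1-yl)phenyl]-3-[4-(methoxymethoxy)-3-(3-methylbut-2-en-1-yl)phenyl]prop-2-yn-1-one | COc1c(C(=O)C#Cc2ccc(OCOC)c(CC=C(C)C)c2)ccc(O)c1CC=C(C)C | intermediate
22 | (E)-3-(diethylamino)-1-[4-hydroxy-2-methoxy-3-(3-methylbut-2-en-1-yl)phenyl]-3-[4-(methoxymethoxy)-3-(3-methylbut-2-en-1-yl)phenyl]prop-2-en-1-one (E geometry expected) | COc1c(C(=O)/C=C(/N(CC)CC)c2ccc(OCOC)c(CC=C(C)C)c2)ccc(O)c1CC=C(C)C | intermediate
23 | 1-[4-hydroxy-2-methoxy-3-(3-methylbut-2-en-1-yl)phenyl]-3-[4-hydroxy-3-(3-methylbut-2-en-1-yl)phenyl]propane-1,3-dione | COc1c(C(=O)CC(=O)c2ccc(O)c(CC=C(C)C)c2)ccc(O)c1CC=C(C)C | target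

Total step count: 11 (diene branch: steps 1–4; diynone branch: steps 5–9; union and endgame: steps 10–11).
Longest linear sequence: 7 steps (steps 5–11, from 4-hydroxybenzaldehyde).

Steps most likely to fail

Step 10. The diene may add to the aryl-capped alkyne or add a second time, the doubly activated diynone may oligomerize, or the diene may be protodesilylated before it reacts. The fallback keeps the cycloaddition but moves it to a simple mono-ynone and makes the diketone by aldol chemistry. It sets out from diene 8, which is combined with commercial but-3-yn-2-one (toluene, rt, dilute acid work-up) to give 1-[4-hydroxy-2-methoxy-3-(3-methylbut-2-en-1-yl)phenyl]ethan-1-one F1. Protection with MOMCl and i-Pr2NEt gives 1-[2-methoxy-4-(methoxymethoxy)-3-(3-methylbut-2-en-1-yl)phenyl]ethan-1-one F2. Its lithium enolate (LiN(i-Pr)2, THF, −78 °C) is added to aldehyde 12 to give the racemic aldol 3-hydroxy-1-[2-methoxy-4-(methoxymethoxy)-3-(3-methylbut-2-en-1-yl)phenyl]-3-[4-(methoxymethoxy)-3-(3-methylbut-2-en-1-yl)phenyl]propan-1-one F3. Oxidation with Dess–Martin periodinane gives 1-[2-methoxy-4-(methoxymethoxy)-3-(3-methylbut-2-en-1-yl)phenyl]-3-[4-(methoxymethoxy)-3-(3-methylbut-2-en-1-yl)phenyl]propane-1,3-dione F4. Cleavage of both MOM ethers with 2 M HCl in MeOH brings the fallback back to the route at target 23.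

Step 3. Chloride may dealkylate the acylated dimethoxycarbenium intermediate to the β-keto ester, or acetyl chloride may be diverted to ketene by the amine, faster than the wanted deprotonation. The fallback gives up the diene and takes ring A from the aromatic pool. It sets out from prenyl bromide 10, which C-alkylates commercial 2,4-dihydroxyacetophenone at C3 (aq KOH, rt) to give 1-[2,4-dihydroxy-3-(3-methylbut-2-en-1-yl)phenyl]ethan-1-one F5. Selective protection of the non-chelated 4-hydroxyl (MOMCl, K2CO3, acetone) gives 1-[2-hydroxy-4-(methoxymethoxy)-3-(3-methylbut-2-en-1-yl)phenyl]ethan-1-one F6. O-Methylation (MeI, K2CO3, DMF) gives F2, which is carried through F3 and F4 exactly as above and rejoins the route at target 23.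

Step 2. The dimethoxycarbenium ion may be O-demethylated by triflate or amine back to the methyl ester instead of losing its α-proton, and the ketene acetal may hydrolyse during isolation. The fallback builds the ketene acetal C=C bond by Horner–Wittig olefination. It sets out from bromide 1, which is oxidized with Me3NO in DMSO (Kornblum-type oxidation) to 4-methylpent-3-enal F7. (Dimethoxymethyl)diphenylphosphine oxide F8, prepared from chlorodiphenylphosphine and trimethyl orthoformate, is lithiated (LiN(i-Pr)2, THF, −78 °C) and added to F7 to give racemic 1-(diphenylphosphoryl)-1,1-dimethoxy-5-methylhex-4-en-2-ol F9. Treatment with KOt-Bu in THF eliminates diphenylphosphinate and returns the route at ketene acetal 5.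

Further compounds
F1 | step 10 | 1-[4-hydroxy-2-methoxy-3-(3-methylbut-2-en-1-yl)phenyl]ethan-1-one | COc1c(C(C)=O)ccc(O)c1CC=C(C)C
F2 | step 10 | 1-[2-methoxy-4-(methoxymethoxy)-3-(3-methylbut-2-en-1-yl)phenyl]ethan-1-one | COCOc1ccc(C(C)=O)c(OC)c1CC=C(C)C
F3 | step 10 | racemic 3-hydroxy-1-[2-methoxy-4-(methoxymethoxy)-3-(3-methylbut-2-en-1-yl)phenyl]-3-[4-(methoxymethoxy)-3-(3-methylbut-2-en-1-yl)phenyl]propan-1-one | COCOc1ccc(C(=O)CC(O)c2ccc(OCOC)c(CC=C(C)C)c2)c(OC)c1CC=C(C)C
F4 | step 10 | 1-[2-methoxy-4-(methoxymethoxy)-3-(3-methylbut-2-en-1-yl)phenyl]-3-[4-(methoxymethoxy)-3-(3-methylbut-2-en-1-yl)phenyl]propane-1,3-dione | COCOc1ccc(C(=O)CC(=O)c2ccc(OCOC)c(CC=C(C)C)c2)c(OC)c1CC=C(C)C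
F5 | step 3 | 1-[2,4-dihydroxy-3-(3-methylbut-2-en-1-yl)phenyl]ethan-1-one | CC(=O)c1ccc(O)c(CC=C(C)C)c1O
F6 | step 3 | 1-[2-hydroxy-4-(methoxymethoxy)-3-(3-methylbut-2-en-1-yl)phenyl]ethan-1-one | CC(=O)c1ccc(OCOC)c(CC=C(C)C)c1O
F7 | step 2 | 4-methylpent-3-enal | CC(C)=CCC=O
F8 | step 2 | (dimethoxymethyl)diphenylphosphine oxide | COC(OC)P(=O)(c1ccccc1)c1ccccc1
F9 | step 2 | racemic 1-(diphenylphosphoryl)-1,1-dimethoxy-5-methylhex-4-en-2-ol | COC(OC)(C(O)CC=C(C)C)P(=O)(c1ccccc1)c1ccccc1
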